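## The problem

The target is 2,4,7-tribromo-3-chloro-1H-indole 13: the pyrrole ring is fully substituted at carbon (Br at C2, Cl at C3), the benzo ring carries bromine at C4 and C7, and only N1–H, C5–H and C6–H remain. There are no stereocentres, so the whole problem is positional. Two kinds of halogen must sit on four defined carbons, and the isomer with chlorine at C2 and bromine at C3 must be excluded. Electrophilic halogenation of an indole reaches C3, then C2, then C5/C6, and never C4/C7 selectively, so the para-dibromo pattern must come with the arene. Three C–Br bonds rule out late zerovalent palladium, alkyllithium and dissolving-metal steps. 2,3-Dihaloindoles are sensitive to acid, light and water (oxindole formation), and their halogens can migrate between C2 and C3, so the last operations must be mild and anhydrous. The feature that opens the key step is the chain Cl–C3–C2–N1: a benzylic CH2Cl carbon ortho to an isocyanide already holds C3 with its chlorine, and the isocyanide carbon is C2. Forming C2–C3 therefore closes the ring with chlorine fixed at C3 and leaves C2 as the only nucleophilic CH for the last bromine.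

## Retrosynthesis

**13 ⇒ 12 (C2–Br).** The C2–Br bond is cut first. In 4,7-dibromo-3-chloro-1H-indole 12 the C3 position is blocked and the benzo ring is deactivated by two bromines, so C2 is the only reactive carbon. Cutting C3–Cl last instead would require a 2-bromoindole, which is less stable and harder to make. The forward step is a mild electrophilic bromination that must not disturb the chlorine at C3.

**12 ⇒ 8 (C2–C3, ring closure).** The pyrrole ring is opened between C2 and C3 to give 1,4-dibromo-2-(chloromethyl)-3-isocyanobenzene 8. This cut is preferred over N1–C2 or N1–C7a because it is the only one in which the chlorine-bearing carbon enters as a benzylic carbon that already carries its chlorine. Precursor 8 is a monocyclic arene with two one-carbon functional groups. The forward reaction asks a hindered lithium amide to remove a CHCl proton to give the carbenoid 9, which must add to the isocyanide carbon to give the imidoyl lithium 10. Tautomerisation to the N-lithioindole 11 and protonation then give 12. The base must spare the ring C–H bonds next to bromine and the isocyanide carbon.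

**8 ⇒ 7 (functional-group level).** Both functions of 8 are traced to N-[3,6-dibromo-2-(hydroxymethyl)phenyl]formamide 7: isocyanide from formamide, chloride from alcohol, both by POCl3 and an amine base. The other option, benzylic metalation of an ortho-tolyl isocyanide followed by an electrophilic chlorine donor, was set aside for three reasons:
- The ring protons ortho to bromine compete with a methyl group for the base.
- The monochloride is more acidic than its precursor and would react further.
- It would make two strong-base steps in a row on a dibromoarene.

With an oxygenated benzylic carbon, the chlorine is introduced without any carbanion.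

**7 ⇒ 5 ⇒ 4 (N-formyl, then oxidation level).** Formamide 7 comes from (2-amino-3,6-dibromophenyl)methanol 5 by formylation. Because the aniline is hindered and electron-poor, both N and O are formylated to give the formamido formate 6, and the formate ester is then cleaved selectively. Alcohol 5 is the borane reduction product of 2-amino-3,6-dibromobenzoic acid 4. The reduction must be chemoselective for CO2H in the presence of two aryl bromides.

**4 ⇒ 2 ⇒ 1 (C–N bond by rearrangement).** The aryl C–N bond of 4 is cut back to a carboxamide carbon: Hofmann rearrangement of 3,6-dibromophthalimide 2, through its ring-opened phthalamate 3. Imide 2 comes from 3,6-dibromophthalic anhydride 1. This is preferred over brominating an aminoarene, where the para position would react first. In 1 the two bromines already flank two equivalent carbonyl carbons, so whichever carbonyl becomes nitrogen, the product is the same 1,2,3,4-tetrasubstituted benzene. All eight carbons of the indole are present in 1.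

## Roads not taken

Alternative 1: The benzo ring is cut at C3a–C4 and C7–C7a. In the forward sense 2,5-dibromothiophene 1,1-dioxide A1 would add as an electron-poor diene across the enecarbamate double bond of tert-butyl 2,3-dihydro-1H-pyrrole-1-carboxylate A2. Loss of SO2 from the adduct would give the cis-fused dibromocyclohexadiene, tert-butyl cis-4,7-dibromo-2,3,3a,7a-tetrahydro-1H-indole-1-carboxylate A3.
- Merits: diene A1 delivers both bromines exactly at C4 and C7, and cycloaddition–extrusion of thiophene dioxides is a known reaction type. On precedent for the key step this road is ahead of the chosen plan.
- Weak points: A3 is two oxidation levels below an indole. It needs dehydrogenation to the indoline level and then to the indole level, where double-bond isomerisation and loss of HBr under forcing conditions cannot be excluded. Boc removal follows. The material then still lacks both pyrrole halogens, which would be added by two successive electrophilic halogenations.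
- Comparison: it builds the ring that can be bought and leaves the hard part, Cl at C3 and Br at C2, entirely to substrate-controlled substitution. The chosen plan places chlorine by construction and needs only one halogenation after ring closure. The step counts are similar.

Alternative 2: The cut is N1–C2 together with C3–Cl. N-[3,6-Dibromo-2-(bromoethynyl)phenyl]-4-methylbenzenesulfonamide A4 would be treated with NCS or CuCl2. Nitrogen adds to the bromine-bearing alkyne carbon while chlorine is delivered to the other, giving 2,4,7-tribromo-3-chloro-1-tosylindole A5.
- Merits: all four halogens are in place in A5 after one ring-forming event and only detosylation remains. Halocyclisation of N-sulfonyl 2-alkynylanilines to 3-haloindoles is well established. In its endgame this route is better than the chosen one, because it avoids the final bromination and its scrambling risk.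
- Weak points: these lie before the key step. Sulfonamide A4 needs an alkyne ortho to nitrogen on a dibromoarene, which means a zerovalent-palladium coupling at an iodide that must be selective against two aryl bromides. That iodide would itself have to be placed ortho to nitrogen against the para preference. A silyl-to-bromoalkyne exchange and a tosyl group on and off follow. The electron-poor 1-bromoalkyne of A4 may be slow towards electrophilic chlorine and may exchange halogen with CuCl2.
- Comparison: the chosen plan uses no palladium, no protecting group and a symmetric C8 starting material, at the price of an untested ring closure.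

Alternative 3: The cut is N1–C7a. 2,5-Dibromobenzaldehyde A6 would be condensed with an azidoacetate ester to methyl (Z)-2-azido-3-(2,5-dibromophenyl)prop-2-enoate A7. Thermolysis of A7 in xylene (Hemetsberger–Knittel) gives a vinyl nitrene that inserts into the only free ortho C–H to give methyl 4,7-dibromo-1H-indole-2-carboxylate A8.
- Merits: the ring closure is proven and its regiochemistry is fixed by the bromine on the other ortho carbon. The ester of A8 tempers the indole so that C3 chlorination should stop cleanly. The sequence from A6 is probably shorter (about five steps). On precedent and length this road is better.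
- Weak points: it uses an azidoacetate and the hot vinyl azide A7. It must end by converting the ester of A8 into bromine through saponification and ipso-bromodecarboxylation at C2 of a 3-chloroindole acid. That is its least secure operation and faces the same C2/C3 halogen-migration question as the chosen endgame, on a less nucleophilic carbon.
- Comparison: the chosen plan avoids azide and nitrene chemistry, fixes chlorine at C3 without relying on substitution selectivity, and leaves a plain C–H bromination as its last step.

Key step: step 6

Assumption: 3,6-dibromophthalic anhydride 1, a catalogue monomer for phthalimide-based materials, is taken as the commercial starting material; the front of the route relies on its symmetry.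

## Route

Step 1
Reactants: 1 3,6-dibromophthalic anhydride (4,7-dibromo-2-benzofuran-1,3-dione)
Product: 2 3,6-dibromophthalimide (4,7-dibromoisoindoline-1,3-dione)
Conditions: NH4OAc, AcOH, reflux
Reagents that add atoms: ammonium acetate, CC(=O)[O-].[NH4+]
Why: Imide formation from a cyclic anhydride and ammonia (amic acid, then cyclodehydration in hot acetic acid); the aryl bromides are inert and the symmetry of 1 is carried into 2.

Step 2
Reactants: 2 3,6-dibromophthalimide
Product: 4 2-amino-3,6-dibromobenzoic acid, via sodium 3,6-dibromo-2-carbamoylbenzoate 3 (not isolated)
Conditions: NaOH, H2O, 0 °C; NaOCl (1.0 equiv), 0 to 75 °C; HCl to pH 3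
Reagents that add atoms: sodium hydroxide, [Na+].[OH-]
Why: Hofmann rearrangement in its classical phthalimide-to-anthranilic acid form: hydroxide opens 2 to the phthalamate 3, hypochlorite N-chlorinates the primary amide and the aryl carbon migrates to nitrogen; since the two carbonyl groups of 2 are equivalent, only one amino acid can result, with one bromine ortho to nitrogen and the other ortho to the carboxyl group.

Step 3
Reactants: 4 2-amino-3,6-dibromobenzoic acid
Product: 5 (2-amino-3,6-dibromophenyl)methanol
Conditions: BH3·THF, THF, 0 °C to reflux; MeOH; aq NaOH
Reagents that add atoms: none
Why: Chemoselective borane reduction of a carboxylic acid through its acyloxyborane; the aryl bromides are not touched by this electrophilic hydride, and the weakly basic aniline is freed from boron in the methanol and base work-up.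

Step 4
Reactants: 5 (2-amino-3,6-dibromophenyl)methanol
Product: 7 N-[3,6-dibromo-2-(hydroxymethyl)phenyl]formamide, via (3,6-dibromo-2-formamidophenyl)methyl formate 6 (not isolated)
Conditions: HCO2H, Ac2O, 55 °C, then 5, THF, 0 °C to rt; KHCO3, MeOH–H2O, rt
Reagents that add atoms: formic acid, OC=O (transferred as acetic formic anhydride, CC(=O)OC=O)
Why: N-Formylation of an aniline with acetic formic anhydride, which transfers only the formyl group; the hindered, electron-poor nitrogen reacts slowly, so the benzylic alcohol is formylated as well (6), and hydrogencarbonate methanolysis then removes the far more labile formate ester while the formanilide stays.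

Step 5
Reactants: 7 N-[3,6-dibromo-2-(hydroxymethyl)phenyl]formamide
Product: 8 1,4-dibromo-2-(chloromethyl)-3-isocyanobenzene
Conditions: POCl3 (2.5 equiv), i-Pr2NEt, CH2Cl2, −20 °C to rt; aq Na2CO3 work-up
Reagents that add atoms: phosphorus oxychloride, O=P(Cl)(Cl)Cl
Why: Two standard POCl3/amine reactions run in one flask, dehydration of the formanilide to the isocyanide (Ugi isocyanide synthesis via the O-phosphorylated imidate) and chlorodehydroxylation of the primary benzylic alcohol via its dichlorophosphate; the alcohol is phosphorylated first in the cold, which removes it as a nucleophile before the formamide is activated, and the hindered base cannot quaternise the benzylic chloride.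

Step 6
Reactants: 8 1,4-dibromo-2-(chloromethyl)-3-isocyanobenzene
Product: 12 4,7-dibromo-3-chloro-1H-indole, via benzylic lithium carbenoid 9 (not isolated), via 2-lithio-3H-indole 10 (not isolated), via N-lithioindole 11 (not isolated)
Conditions: lithium 2,2,6,6-tetramethylpiperidide (from n-BuLi and 2,2,6,6-tetramethylpiperidine, 1.3 equiv), THF, slow addition of 8 at −78 °C, then −78 to −20 °C; aq NH4Cl
Reagents that add atoms: none
Why: Proposed new method: the hindered amide removes a benzylic proton of 8, acidified by chlorine, by the ortho isocyano group and by the dibromoarene, to give the α-chloro benzylic lithium 9, whose carbanion adds to the divalent isocyanide carbon, forming C2–C3 and closing the pyrrole ring in a 5-endo-dig mode as the imidoyl lithium 10. Proton transfer from C3 to C2, relayed by the tetramethylpiperidine set free in the first step, gives the aromatic N-lithioindole 11, and aqueous NH4Cl liberates 12. The closest known reaction type is the lithium amide-induced cyclisation of ortho-methyl- and ortho-alkylphenyl isocyanides to indoles (Ito–Saegusa indole synthesis); what is new is that the cyclising carbanion is an α-chloro carbenoid. No stereocentre is created in 12: C3 of 10 is stereogenic only transiently and becomes planar on tautomerisation. The step needs chemoselectivity for benzylic deprotonation over ring metalation next to bromine, over addition of the base to the isocyanide and over self-condensation of the carbenoid; the higher acidity of the CHCl proton, the bulky non-nucleophilic amide, slow addition of 8 to the base in the cold and the ortho position of the internal trap are expected to secure it. Chlorine should not be lost on the productive path, because the C2 anion of 10 could expel it only by forming a cumulated double bond inside a five-membered ring.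

Step 7
Reactants: 12 4,7-dibromo-3-chloro-1H-indole
Product: 13 2,4,7-tribromo-3-chloro-1H-indole
Conditions: NBS (1.05 equiv), anhydrous DMF, 0 °C to rt, dark
Reagents that add atoms: N-bromosuccinimide, O=C1CCC(=O)N1Br
Why: Electrophilic bromination of a 3-substituted indole at C2 with NBS, the standard entry to 2-bromo-3-haloindoles; C3 is blocked, the benzo ring is deactivated by its two bromines, and anhydrous, acid-free conditions keep the dihaloindole from hydrolysing to an oxindole.

## Compound list

1 | 3,6-dibromophthalic anhydride (4,7-dibromo-2-benzofuran-1,3-dione) | O=C1OC(=O)c2c(Br)ccc(Br)c12 | starting material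
2 | 3,6-dibromophthalimide (4,7-dibromoisoindoline-1,3-dione) | O=C1NC(=O)c2c(Br)ccc(Br)c12 | intermediate
3 | sodium 3,6-dibromo-2-carbamoylbenzoate (not isolated) | NC(=O)c1c(Br)ccc(Br)c1C(=O)[O-].[Na+] | intermediate
4 | 2-amino-3,6-dibromobenzoic acid | Nc1c(Br)ccc(Br)c1C(O)=O | intermediate
5 | (2-amino-3,6-dibromophenyl)methanol | Nc1c(Br)ccc(Br)c1CO | intermediate
6 | (3,6-dibromo-2-formamidophenyl)methyl formate (not isolated) | O=CNc1c(Br)ccc(Br)c1COC=O | intermediate
7 | N-[3,6-dibromo-2-(hydroxymethyl)phenyl]formamide | O=CNc1c(Br)ccc(Br)c1CO | intermediate
8 | 1,4-dibromo-2-(chloromethyl)-3-isocyanobenzene | [C-]#[N+]c1c(Br)ccc(Br)c1CCl | intermediate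
9 | chloro(3,6-dibromo-2-isocyanophenyl)methyllithium, the benzylic lithium carbenoid (not isolated) | [Li]C(Cl)c1c(Br)ccc(Br)c1[N+]#[C-] | intermediate
10 | (4,7-dibromo-3-chloro-3H-indol-2-yl)lithium, racemic at C3 and transient (not isolated) | [Li]C1=Nc2c(Br)ccc(Br)c2C1Cl | intermediate
11 | 4,7-dibromo-3-chloro-1-lithioindole (not isolated) | [Li]n1cc(Cl)c2c(Br)ccc(Br)c12 | intermediate
12 | 4,7-dibromo-3-chloro-1H-indole | Clc1c[nH]c2c(Br)ccc(Br)c12 | intermediate
13 | 2,4,7-tribromo-3-chloro-1H-indole | Clc1c(Br)[nH]c2c(Br)ccc(Br)c12 | target

## Step count and risks

Total steps: 7. Longest linear sequence: 7 steps (1 to 13).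

**Step 6 (key step, new method).** The most likely failure is decomposition of the carbenoid before it cyclises. An α-chloro carbanion is less nucleophilic than the parent benzylic anion, so ring closure may need warming beyond the temperature at which the carbenoid self-alkylates or loses chloride. Ring metalation next to bromine with subsequent bromine migration, and addition of the amide to the isocyanide, are further drains.

Fallback, by known chemistry, from 5 back to 12: triphenylphosphine hydrobromide in refluxing MeCN would convert the benzylic alcohol of 5 into [(2-amino-3,6-dibromophenyl)methyl]triphenylphosphonium bromide F1. Acetic formic anhydride in CH2Cl2 would formylate the nitrogen to give [(3,6-dibromo-2-formamidophenyl)methyl]triphenylphosphonium bromide F2. KOt-Bu in hot toluene would form the ylide, which closes onto the formamide carbonyl in an intramolecular Wittig reaction to 4,7-dibromo-1H-indole F3. This forms the same C2–C3 bond from a phosphorus-stabilised benzylic carbanion. NCS in DMF would then chlorinate C3, the innate site of indole substitution, to give 12.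

**Step 5.** Two processes may interfere. The chloride displacement may stall at the doubly ortho-substituted benzylic dichlorophosphate, which would be lost as a phosphate on aqueous work-up. Alternatively, the hydroxyl or formamide oxygen may cyclise onto its activated neighbour to a 4H-3,1-benzoxazine.

Fallback from 6 back to 8, keeping the oxygen masked while the formamide is activated and removing the formamide before a benzylic leaving group exists: 6 would be isolated by leaving out the hydrogencarbonate methanolysis of step 4. POCl3 and Et3N in CH2Cl2 at 0 °C would dehydrate its formamide to (3,6-dibromo-2-isocyanophenyl)methyl formate F4. KHCO3 in MeOH–H2O at rt would cleave the formate ester to (3,6-dibromo-2-isocyanophenyl)methanol F5. An Appel chlorination (PPh3, CCl4, CH2Cl2, rt), a neutral reagent pair that isocyanides tolerate, would then give 8.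

**Step 7.** Bromination may proceed by attack at C3 followed by migration of chlorine instead of bromine, which scrambles the halogen positions. Over-bromination at C5/C6 or oxidation to an oxindole by adventitious water are also possible.

Fallback from 12 back to 13, replacing electrophilic substitution by directed metalation: di-tert-butyl dicarbonate with catalytic 4-dimethylaminopyridine would give tert-butyl 4,7-dibromo-3-chloroindole-1-carboxylate F6. Lithium diisopropylamide in THF at −78 °C would remove the C2 proton, the most acidic one, and 1,2-dibromo-1,1,2,2-tetrachloroethane would give tert-butyl 2,4,7-tribromo-3-chloroindole-1-carboxylate F7. Trifluoroacetic acid in CH2Cl2 would remove the carbamate to give 13.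

**Step 2.** Hypochlorite may chlorinate the electron-rich anthranilate at its free para carbon, or the hindered N-chloroamide may rearrange incompletely.

Fallback from 1 back to 4, a Curtius-type route with no oxidant: azidotrimethylsilane in hot toluene would open the anhydride to an acyl azide, which rearranges and recloses to 5,8-dibromo-2H-3,1-benzoxazine-2,4(1H)-dione (5,8-dibromoisatoic anhydride) F8. Aqueous NaOH followed by acidification would hydrolyse and decarboxylate it to 4.

## Further compounds

F1 | step 6 | [(2-amino-3,6-dibromophenyl)methyl]triphenylphosphonium bromide | Nc1c(Br)ccc(Br)c1C[P+](c1ccccc1)(c1ccccc1)c1ccccc1.[Br-]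
F2 | step 6 | [(3,6-dibromo-2-formamidophenyl)methyl]triphenylphosphonium bromide | O=CNc1c(Br)ccc(Br)c1C[P+](c1ccccc1)(c1ccccc1)c1ccccc1.[Br-]
F3 | step 6 | 4,7-dibromo-1H-indole | Brc1ccc(Br)c2[nH]ccc12
F4 | step 5 | (3,6-dibromo-2-isocyanophenyl)methyl formate | [C-]#[N+]c1c(Br)ccc(Br)c1COC=O
F5 | step 5 | (3,6-dibromo-2-isocyanophenyl)methanol | [C-]#[N+]c1c(Br)ccc(Br)c1CO
F6 | step 7 | tert-butyl 4,7-dibromo-3-chloroindole-1-carboxylate | CC(C)(C)OC(=O)n1cc(Cl)c2c(Br)ccc(Br)c12
F7 | step 7 | tert-butyl 2,4,7-tribromo-3-chloroindole-1-carboxylate | CC(C)(C)OC(=O)n1c(Br)c(Cl)c2c(Br)ccc(Br)c12
F8 | step 2 | 5,8-dibromo-2H-3,1-benzoxazine-2,4(1H)-dione | O=C1Nc2c(Br)ccc(Br)c2C(=O)O1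
A1 | alternative 1 | 2,5-dibromothiophene 1,1-dioxide | O=S1(=O)C(Br)=CC=C1Br
A2 | alternative 1 | tert-butyl 2,3-dihydro-1H-pyrrole-1-carboxylate | CC(C)(C)OC(=O)N1CCC=C1
A3 | alternative 1 | tert-butyl cis-4,7-dibromo-2,3,3a,7a-tetrahydro-1H-indole-1-carboxylate (racemic) | CC(C)(C)OC(=O)N1CC[C@H]2C(Br)=CC=C(Br)[C@@H]12
A4 | alternative 2 | N-[3,6-dibromo-2-(bromoethynyl)phenyl]-4-methylbenzenesulfonamide | Cc1ccc(cc1)S(=O)(=O)Nc1c(Br)ccc(Br)c1C#CBr
A5 | alternative 2 | 2,4,7-tribromo-3-chloro-1-tosylindole | Cc1ccc(cc1)S(=O)(=O)n1c(Br)c(Cl)c2c(Br)ccc(Br)c12
A6 | alternative 3 | 2,5-dibromobenzaldehyde | O=Cc1cc(Br)ccc1Br
A7 | alternative 3 | methyl (Z)-2-azido-3-(2,5-dibromophenyl)prop-2-enoate | COC(=O)/C(N=[N+]=[N-])=C/c1cc(Br)ccc1Br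
A8 | alternative 3 | methyl 4,7-dibromo-1H-indole-2-carboxylate | COC(=O)c1cc2c(Br)ccc(Br)c2[nH]1
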